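**Retrosynthetic overview**

- The strategy rests on the C6–C7 bond that joins the 1,2-dioxane (O1, O2, C3 to C6) to the trans-2,5-disubstituted tetrahydrofuran (O, C7 to C10). Its erythro C6–OO and C7–O bonds, flanked 1,4 by C3–O and C10–O, are the imprint of a trans-6,7-epoxide opened at C6 by a C3 peroxide while the epoxide oxygen closes on C10.
- Disconnections, last to first: C18–C19 (Stille coupling of a Z-vinyl iodide with a Z-vinylstannane); C3–H (ionic reduction of a 3-methoxy peroxy ketal); O–C6 and O–C10 together (anionic relay from a C3 hydroperoxy ketal across a (6S,7S)-epoxide onto an (S)-C10 mesylate).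
- The hydroperoxy ketal comes from ozonolysis in methanol of a 1,1-disubstituted alkene. C4–C5 comes from an epoxy triflate and the isoprenol dianion, the epoxide from Sharpless epoxidation of an allylic alcohol (acrylate cross-metathesis, then reduction), and C10 from (R)-1,2-epoxyhex-5-ene and a C12–C18 Grignard reagent.
- Ring order: epoxide first, then in one operation the 1,2-dioxane followed by the tetrahydrofuran; the diene tail is attached at the end.

Key step: step 11

Remark on the chemistry: locants C1 to C24 are those of the target chain (C1 carboxyl carbon, C3 and C6 the dioxane carbons, C7 and C10 the tetrahydrofuran carbons, C24 the terminal CH2).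
Remark on the chemistry: the alkyne is carried as its triisopropylsilyl derivative and the C1 hydroxyl as a triisopropylsilyl ether. An alkynyl trimethylsilyl group would be stripped by hydroxide in DMF in step 11, and a free hydroxyl would consume the silyl triflate of step 12. One buffered fluoride treatment (step 13) removes both groups.
Assumption: the six starting materials are bought, the epoxide in high enantiomeric purity.

**Route**

Step 1
Reactants: 1 ethynyltriisopropylsilane; 2 1,5-dibromopentane
Product: 4 (7-bromohept-1-yn-1-yl)triisopropylsilane, via lithium acetylide 3 (not isolated)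
Conditions: n-BuLi, THF, −78 to 0 °C; then 2 (4 equiv), DMPU, 0 °C to rt
Reagents that add atoms: none
Why: SN2 alkylation of a lithium acetylide by a primary bromide in a dipolar aprotic co-solvent, with the dibromide in excess so that monoalkylation dominates and the surplus is distilled off.

Step 2
Reactants: 4 (7-bromohept-1-yn-1-yl)triisopropylsilane; 5 (R)-1,2-epoxyhex-5-ene
Product: 7 (5S)-13-(triisopropylsilyl)tridec-1-en-12-yn-5-ol, via Grignard reagent 6 (not isolated)
Conditions: Mg, THF, rt; then CuI (10 mol%), 5, −30 to 0 °C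
Reagents that add atoms: none
Why: Copper-catalysed Grignard opening of a terminal epoxide occurs at the unhindered CH2 (C11), so no bond at C10 is touched and the stereocentre of 5 is carried over unchanged (the descriptor changes from R to S only because the chain priorities change).

Step 3
Reactants: 7 (5S)-13-(triisopropylsilyl)tridec-1-en-12-yn-5-ol
Product: 8 (5S)-13-(triisopropylsilyl)tridec-1-en-12-yn-5-yl methanesulfonate
Conditions: MsCl, Et3N, CH2Cl2, 0 °C
Reagents that add atoms: methanesulfonyl chloride CS(=O)(=O)Cl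
Why: Sulfonylation at oxygen (mesylation) keeps the C10 configuration and installs the leaving group before any epoxide exists, so a free C10 hydroxyl can never open the later epoxide.

Step 4
Reactants: 8 (5S)-13-(triisopropylsilyl)tridec-1-en-12-yn-5-yl methanesulfonate; 9 methyl acrylate
Product: 10 methyl (2E,6S)-6-(methylsulfonyloxy)-14-(triisopropylsilyl)tetradec-2-en-13-ynoate
Conditions: second-generation Hoveyda–Grubbs catalyst RuCl2(H2IMes)(=CH-C6H4-2-OiPr) (5 mol%), 9 (5 equiv), CH2Cl2, 40 °C
Reagents that add atoms: none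
Why: Olefin cross-metathesis of a terminal alkene with an electron-poor acrylate is selective for the cross product and gives the E-enoate, while the hindered silyl alkyne and the mesylate should not engage the ruthenium carbene.

Step 5
Reactants: 10 methyl (2E,6S)-6-(methylsulfonyloxy)-14-(triisopropylsilyl)tetradec-2-en-13-ynoate
Product: 11 (2E,6S)-1-hydroxy-14-(triisopropylsilyl)tetradec-2-en-13-yn-6-yl methanesulfonate
Conditions: i-Bu2AlH (2.5 equiv), CH2Cl2, −78 °C; aq KNaC4H4O6
Reagents that add atoms: none
Why: Hydride reduction of the conjugated ester by i-Bu2AlH goes 1,2 to the allylic alcohol at −78 °C, a temperature at which the secondary mesylate and the silyl alkyne are not attacked.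

Step 6
Reactants: 11 (2E,6S)-1-hydroxy-14-(triisopropylsilyl)tetradec-2-en-13-yn-6-yl methanesulfonate
Product: 12 [(2S,3S)-3-[(3S)-3-(methylsulfonyloxy)-11-(triisopropylsilyl)undec-10-yn-1-yl]oxiran-2-yl]methanol (6S,7S,10S in target numbering)
Conditions: Ti(OiPr)4 (0.2 equiv), L-(+)-diethyl tartrate (0.25 equiv), t-BuOOH, 4 Å sieves, CH2Cl2, −20 °C
Reagents that add atoms: tert-butyl hydroperoxide CC(C)(C)OO
Why: Sharpless asymmetric epoxidation, directed by the allylic hydroxyl, is reagent-controlled, and the L-(+)-tartrate titanium complex delivers oxygen to the face of an E-allylic alcohol that gives the (2S,3S)-epoxy alcohol, which sets C6 and C7 as S and S.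

Step 7
Reactants: 12 the (6S,7S,10S)-epoxy alcohol
Product: 13 [(2S,3S)-3-[(3S)-3-(methylsulfonyloxy)-11-(triisopropylsilyl)undec-10-yn-1-yl]oxiran-2-yl]methyl trifluoromethanesulfonate
Conditions: Tf2O, 2,6-lutidine, CH2Cl2, −78 °C; used cold and at once
Reagents that add atoms: trifluoromethanesulfonic anhydride O=S(=O)(OS(=O)(=O)C(F)(F)F)C(F)(F)F
Why: O-Triflation of the primary alcohol with a hindered pyridine base activates C5 without touching any stereocentre, and the epoxy triflate is taken on directly because such triflates do not keep.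

Step 8
Reactants: 13 the epoxy triflate; 14 3-methylbut-3-en-1-ol (isoprenol)
Product: 16 (3S)-1-[(2S,3S)-3-(5-hydroxy-3-methylidenepentyl)oxiran-2-yl]-11-(triisopropylsilyl)undec-10-yn-3-yl methanesulfonate, via isoprenol dianion 15 (not isolated)
Conditions: 14, n-BuLi (2 equiv), TMEDA, Et2O, 0 °C to rt; then 13, THF, −78 °C, cold NH4Cl quench
Reagents that add atoms: none
Why: SN2 alkylation of the allylic terminus of the isoprenol dianion (made by alkoxide-directed allylic lithiation) by the primary triflate forms C4–C5 at −78 °C, where the triflate should react far faster than the epoxide or the secondary mesylate, and the two termini of the 2-substituted allyl anion are equivalent so only one regioisomer can form.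

Step 9
Reactants: 16 the alkene alcohol
Product: 17 (3S)-1-[(2S,3S)-3-[3-methylidene-5-(triisopropylsilyloxy)pentyl]oxiran-2-yl]-11-(triisopropylsilyl)undec-10-yn-3-yl methanesulfonate
Conditions: i-Pr3SiCl, imidazole, DMF, 0 °C to rt
Reagents that add atoms: chlorotriisopropylsilane CC(C)[Si](Cl)(C(C)C)C(C)C
Why: Silyl ether protection of the only hydroxyl means the next three steps see no free OH, and the bulky group should withstand both hydroxide and the silyl triflate.

Step 10
Reactants: 17 the 1,1-disubstituted alkene
Product: 19 (3S)-1-[(2S,3S)-3-[3-hydroperoxy-3-methoxy-5-(triisopropylsilyloxy)pentyl]oxiran-2-yl]-11-(triisopropylsilyl)undec-10-yn-3-yl methanesulfonate (both C3 epimers), via carbonyl oxide 18 (not isolated)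
Conditions: O3, CH2Cl2/MeOH (4:1), NaHCO3, −78 °C; N2 purge, no reductant
Reagents that add atoms: ozone [O-][O+]=O; methanol CO
Why: Ozonolysis of the electron-rich 1,1-disubstituted alkene gives a primary ozonide that should fragment to formaldehyde and the more substituted C3 carbonyl oxide, which methanol traps as the α-methoxy hydroperoxide, while the hindered silyl alkyne reacts far more slowly with ozone and C3 need not be controlled because it is reset in step 12.

Step 11
Reactants: 19 the C3 hydroperoxy ketal
Product: 22 (6R)-3-methoxy-3-[2-(triisopropylsilyloxy)ethyl]-6-[(2S,5R)-5-[8-(triisopropylsilyl)oct-7-yn-1-yl]oxolan-2-yl]-1,2-dioxane (both C3 epimers), via caesium peroxide 20 (not isolated), via dioxane alkoxide 21 (not isolated)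
Conditions: CsOH·H2O (1.5 equiv), DMF, 0 °C to rt
Reagents that add atoms: none
Why: Proposed new method: caesium hydroxide deprotonates the hydroperoxy ketal, the peroxide anion opens the trans-epoxide at C6 from the rear to close the 1,2-dioxane (O1, O2, C3 to C6; 6-exo-tet, new O–C6 bond), and the C7 alkoxide released in that event displaces the C10 mesylate to close the tetrahydrofuran (O, C7 to C10; 5-exo-tet, new O–C10 bond), the irreversible second closure drawing the first one forward. The closest known reaction types are the intramolecular 6-exo opening of epoxides by tethered hydroperoxides to 1,2-dioxanes, the base-mediated cyclisation of hydroperoxy ketal anions onto sulfonates, and epoxide-to-sulfonate relays to tetrahydrofurans in polyether and acetogenin chemistry; a relay started by a peroxide anion that chains the two has not been shown. All three new configurations are substrate-controlled by SN2 geometry: C6 goes from S to R by inversion, C7 keeps its oxygen and stays S, and C10 goes from S to R by inversion, which makes C6/C7 erythro and the tetrahydrofuran 2,5-trans. The step needs attack at C6 (6-exo) and not at C7 (7-endo) and clean inversion at C6 and C10; the two-carbon tethers C4–C5 and C8–C9 allow a collinear approach only for the exo modes, so no reagent control is required. The substrate is built to leave few exits: the peroxide oxygen is the only nucleophile on the ketal carbon, C3 carries no hydrogen for Kornblum–DeLaMare fragmentation, the hindered silyl groups should resist hydroxide at this temperature, and the C3 epimer mixture is harmless because C3 is reset in step 12.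

Step 12
Reactants: 22 the 3-methoxy-1,2-dioxane
Product: 24 (3R,6R)-3-[2-(triisopropylsilyloxy)ethyl]-6-[(2S,5R)-5-[8-(triisopropylsilyl)oct-7-yn-1-yl]oxolan-2-yl]-1,2-dioxane, via peroxycarbenium triflate 23 (not isolated)
Conditions: Et3SiH (5 equiv), Me3SiOTf (1.2 equiv), CH2Cl2, −78 °C
Reagents that add atoms: none
Why: Ionic reduction in which Me3SiOTf removes the exocyclic methoxide to give the cyclic peroxycarbenium ion (the known mode of Lewis acid substitution of 3-alkoxy-1,2-dioxanes) and Et3SiH should deliver hydride axially to the half-chair that holds the C6 substituent pseudo-equatorial, which puts both ring substituents equatorial (3,6-trans) and sets C3 as R from either C3 epimer.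

Step 13
Reactants: 24 the bis-silylated dioxane
Product: 25 2-[(3R,6R)-6-[(2S,5R)-5-(oct-7-yn-1-yl)oxolan-2-yl]-1,2-dioxan-3-yl]ethan-1-ol
Conditions: Bu4NF (3 equiv), AcOH (3 equiv), THF, 0 °C to rt
Reagents that add atoms: none
Why: Fluoride-mediated desilylation cleaves the O–Si bond of the silyl ether and the C–Si bond of the silyl alkyne in one operation, with acetic acid buffering the medium so that the peroxide is not exposed to strong base.

Step 14
Reactants: 25 the alkynyl alcohol
Product: 26 2-[(3R,6R)-6-[(2S,5R)-5-(8-iodooct-7-yn-1-yl)oxolan-2-yl]-1,2-dioxan-3-yl]ethan-1-ol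
Conditions: N-iodosuccinimide, AgNO3 (10 mol%), acetone, rt, dark
Reagents that add atoms: N-iodosuccinimide O=C1CCC(=O)N1I
Why: Silver-catalysed electrophilic iodination of the terminal alkyne through the silver acetylide gives the 1-iodoalkyne under neutral conditions that leave the alcohol and the peroxide untouched.

Step 15
Reactants: 26 the iodoalkyne
Product: 27 2-[(3R,6R)-6-[(2S,5R)-5-[(7Z)-8-iodooct-7-en-1-yl]oxolan-2-yl]-1,2-dioxan-3-yl]ethan-1-ol
Conditions: 2-nitrobenzenesulfonyl hydrazide (excess), Et3N, THF/i-PrOH (1:1), rt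
Reagents that add atoms: none
Why: Diimide reduction, with diimide generated in the flask, adds H2 syn across the iodoalkyne to give the Z-iodoalkene, and diimide is known to spare O–O bonds.

Step 16
Reactants: 27 the (Z)-vinyl iodide alcohol
Product: 28 2-[(3R,6R)-6-[(2S,5R)-5-[(7Z)-8-iodooct-7-en-1-yl]oxolan-2-yl]-1,2-dioxan-3-yl]acetic acid
Conditions: TEMPO (20 mol%), PhI(OAc)2 (2.5 equiv), MeCN/H2O (1:1), rt
Reagents that add atoms: water O
Why: Oxoammonium-mediated oxidation (TEMPO with PhI(OAc)2 as terminal oxidant) in aqueous acetonitrile takes the primary alcohol through the aldehyde hydrate to the acid under mildly acidic conditions that should avoid β-elimination of the peroxide and leave the vinyl iodide alone.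

Step 17
Reactants: 29 hex-5-en-1-yne
Product: 30 (Z)-tributyl(hexa-1,5-dien-1-yl)stannane
Conditions: Bu3SnH, ZrCl4 (20 mol%), toluene, 0 °C
Reagents that add atoms: tributyltin hydride CCCC[SnH](CCCC)CCCC
Why: Lewis acid-catalysed hydrostannation of a terminal alkyne proceeds by anti addition of H and Sn, which gives the (Z)-vinylstannane, and the isolated terminal alkene is not hydrostannated in the absence of a radical initiator.

Step 18
Reactants: 28 the (Z)-vinyl iodide acid; 30 (Z)-tributyl(hexa-1,5-dien-1-yl)stannane
Product: 31 2-[(3R,6R)-6-[(2S,5R)-5-[(7Z,9Z)-tetradeca-7,9,13-trien-1-yl]oxolan-2-yl]-1,2-dioxan-3-yl]acetic acid (target, CNP0186740.5)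
Conditions: Pd(PPh3)4 (10 mol%), CuI (20 mol%), CsF (3 equiv), DMF, rt, dark
Reagents that add atoms: none
Why: Stille coupling, in which oxidative addition of the vinyl iodide to zerovalent palladium, copper- and fluoride-assisted transmetallation of the vinylstannane and reductive elimination all proceed with retention, so the two Z alkenes are joined as the (17Z,19Z)-diene at room temperature with the acid carried as its caesium salt.

**Compound list**

1 | ethynyltriisopropylsilane | C#C[Si](C(C)C)(C(C)C)C(C)C | starting material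
2 | 1,5-dibromopentane | BrCCCCCBr | starting material
3 | lithium (triisopropylsilyl)acetylide | [Li]C#C[Si](C(C)C)(C(C)C)C(C)C | intermediate (not isolated)
4 | (7-bromohept-1-yn-1-yl)triisopropylsilane | BrCCCCCC#C[Si](C(C)C)(C(C)C)C(C)C | intermediate
5 | (R)-1,2-epoxyhex-5-ene | C=CCC[C@@H]1CO1 | starting material
6 | [7-(triisopropylsilyl)hept-6-yn-1-yl]magnesium bromide | Br[Mg]CCCCCC#C[Si](C(C)C)(C(C)C)C(C)C | intermediate (not isolated)
7 | (5S)-13-(triisopropylsilyl)tridec-1-en-12-yn-5-ol | C=CCC[C@@H](O)CCCCCCC#C[Si](C(C)C)(C(C)C)C(C)C | intermediate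
8 | (5S)-13-(triisopropylsilyl)tridec-1-en-12-yn-5-yl methanesulfonate | C=CCC[C@@H](OS(C)(=O)=O)CCCCCCC#C[Si](C(C)C)(C(C)C)C(C)C | intermediate
9 | methyl acrylate | C=CC(=O)OC | starting material
10 | methyl (2E,6S)-6-(methylsulfonyloxy)-14-(triisopropylsilyl)tetradec-2-en-13-ynoate | COC(=O)/C=C/CC[C@@H](OS(C)(=O)=O)CCCCCCC#C[Si](C(C)C)(C(C)C)C(C)C | intermediate
11 | (2E,6S)-1-hydroxy-14-(triisopropylsilyl)tetradec-2-en-13-yn-6-yl methanesulfonate | OC/C=C/CC[C@@H](OS(C)(=O)=O)CCCCCCC#C[Si](C(C)C)(C(C)C)C(C)C | intermediate
12 | (6S,7S,10S)-epoxy alcohol, [(2S,3S)-3-[(3S)-3-(methylsulfonyloxy)-11-(triisopropylsilyl)undec-10-yn-1-yl]oxiran-2-yl]methanol | OC[C@@H]1O[C@H]1CC[C@@H](OS(C)(=O)=O)CCCCCCC#C[Si](C(C)C)(C(C)C)C(C)C | intermediate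
13 | primary triflate of 12 | O=S(=O)(OC[C@@H]1O[C@H]1CC[C@@H](OS(C)(=O)=O)CCCCCCC#C[Si](C(C)C)(C(C)C)C(C)C)C(F)(F)F | intermediate
14 | 3-methylbut-3-en-1-ol (isoprenol) | C=C(C)CCO | starting material
15 | dilithium dianion of isoprenol, lithium 3-(lithiomethyl)but-3-en-1-olate | [Li]CC(=C)CCO[Li] | intermediate (not isolated)
16 | (3S)-1-[(2S,3S)-3-(5-hydroxy-3-methylidenepentyl)oxiran-2-yl]-11-(triisopropylsilyl)undec-10-yn-3-yl methanesulfonate | C=C(CCO)CC[C@@H]1O[C@H]1CC[C@@H](OS(C)(=O)=O)CCCCCCC#C[Si](C(C)C)(C(C)C)C(C)C | intermediate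
17 | triisopropylsilyl ether of 16 | C=C(CCO[Si](C(C)C)(C(C)C)C(C)C)CC[C@@H]1O[C@H]1CC[C@@H](OS(C)(=O)=O)CCCCCCC#C[Si](C(C)C)(C(C)C)C(C)C | intermediate
18 | C3 carbonyl oxide from 17 | [O-][O+]=C(CCO[Si](C(C)C)(C(C)C)C(C)C)CC[C@@H]1O[C@H]1CC[C@@H](OS(C)(=O)=O)CCCCCCC#C[Si](C(C)C)(C(C)C)C(C)C | intermediate (not isolated)
19 | C3 methoxy hydroperoxy ketal with (6S,7S)-epoxide and (10S)-mesylate, both C3 epimers | COC(OO)(CCO[Si](C(C)C)(C(C)C)C(C)C)CC[C@@H]1O[C@H]1CC[C@@H](OS(C)(=O)=O)CCCCCCC#C[Si](C(C)C)(C(C)C)C(C)C | intermediate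
20 | caesium peroxide of 19 | [Cs+].COC(O[O-])(CCO[Si](C(C)C)(C(C)C)C(C)C)CC[C@@H]1O[C@H]1CC[C@@H](OS(C)(=O)=O)CCCCCCC#C[Si](C(C)C)(C(C)C)C(C)C | intermediate (not isolated)
21 | caesium C7 alkoxide of the closed 1,2-dioxane, C10 mesylate intact | [Cs+].[O-][C@@H](CC[C@@H](OS(C)(=O)=O)CCCCCCC#C[Si](C(C)C)(C(C)C)C(C)C)[C@H]1CCC(CCO[Si](C(C)C)(C(C)C)C(C)C)(OC)OO1 | intermediate (not isolated)
22 | (6R)-3-methoxy-3-[2-(triisopropylsilyloxy)ethyl]-6-[(2S,5R)-5-[8-(triisopropylsilyl)oct-7-yn-1-yl]oxolan-2-yl]-1,2-dioxane, both C3 epimers | CC(C)[Si](C(C)C)(C(C)C)C#CCCCCCC[C@@H]1CC[C@@H]([C@H]2CCC(CCO[Si](C(C)C)(C(C)C)C(C)C)(OC)OO2)O1 | intermediate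
23 | cyclic peroxycarbenium triflate from 22 | CC(C)[Si](C(C)C)(C(C)C)C#CCCCCCC[C@@H]1CC[C@@H]([C@H]2CCC(CCO[Si](C(C)C)(C(C)C)C(C)C)=[O+]O2)O1.[O-]S(=O)(=O)C(F)(F)F | intermediate (not isolated)
24 | (3R,6R)-3-[2-(triisopropylsilyloxy)ethyl]-6-[(2S,5R)-5-[8-(triisopropylsilyl)oct-7-yn-1-yl]oxolan-2-yl]-1,2-dioxane | CC(C)[Si](C(C)C)(C(C)C)C#CCCCCCC[C@@H]1CC[C@@H]([C@H]2CC[C@H](CCO[Si](C(C)C)(C(C)C)C(C)C)OO2)O1 | intermediate
25 | 2-[(3R,6R)-6-[(2S,5R)-5-(oct-7-yn-1-yl)oxolan-2-yl]-1,2-dioxan-3-yl]ethan-1-ol | C#CCCCCCC[C@@H]1CC[C@@H]([C@H]2CC[C@H](CCO)OO2)O1 | intermediate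
26 | 2-[(3R,6R)-6-[(2S,5R)-5-(8-iodooct-7-yn-1-yl)oxolan-2-yl]-1,2-dioxan-3-yl]ethan-1-ol | IC#CCCCCCC[C@@H]1CC[C@@H]([C@H]2CC[C@H](CCO)OO2)O1 | intermediate
27 | 2-[(3R,6R)-6-[(2S,5R)-5-[(7Z)-8-iodooct-7-en-1-yl]oxolan-2-yl]-1,2-dioxan-3-yl]ethan-1-ol | I/C=C\CCCCCC[C@@H]1CC[C@@H]([C@H]2CC[C@H](CCO)OO2)O1 | intermediate
28 | 2-[(3R,6R)-6-[(2S,5R)-5-[(7Z)-8-iodooct-7-en-1-yl]oxolan-2-yl]-1,2-dioxan-3-yl]acetic acid | I/C=C\CCCCCC[C@@H]1CC[C@@H]([C@H]2CC[C@H](CC(=O)O)OO2)O1 | intermediate
29 | hex-5-en-1-yne | C#CCCC=C | starting material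
30 | (Z)-tributyl(hexa-1,5-dien-1-yl)stannane | C=CCC/C=C\[Sn](CCCC)(CCCC)CCCC | intermediate
31 | 2-[(3R,6R)-6-[(2S,5R)-5-[(7Z,9Z)-tetradeca-7,9,13-trien-1-yl]oxolan-2-yl]-1,2-dioxan-3-yl]acetic acid, CNP0186740.5 | C=CCC/C=C\C=C/CCCCCC[C@@H]1CC[C@@H]([C@H]2CC[C@H](CC(=O)O)OO2)O1 | target

**Step count and risks**

Total step count: 18. Longest linear sequence: 17 steps (steps 1 to 16 and step 18); step 17 is a one-step side branch.

Steps most likely to fail:

1. Step 11 (the step labelled as a proposed new method). The hydroperoxy ketal anion may decompose in the strongly basic medium before it reaches C6, the peroxide anion may leak to C7 (7-endo), or the freshly formed dioxane may undergo base-induced Kornblum–DeLaMare cleavage at C6–H while the alkoxide waits to close. The fallback uses known reactions only and uncouples the two ring closures. Setting out from 19, the 1,2-dioxane is closed alone under weakly basic, protic conditions (Et2NH in CF3CH2OH, rt). There the neutral hydroperoxide opens the hydrogen-bond-activated epoxide 6-exo and the C7 hydroxyl is never ionised, so the hydroxy mesylate F1 can be isolated. A separate Williamson etherification (NaH, THF, 0 °C; 5-exo-tet with inversion at C10), as practised for tetrahydrofurans from hydroxy sulfonates, then closes the second ring, and the sequence comes back to the route at 22.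

2. Step 8. The allylic dilithium reagent is a strong base and may deprotonate the mesylate methyl group, eliminate or displace the secondary sulfonate, open the epoxide, or be alkylated at oxygen instead of displacing the triflate cleanly at carbon. The fallback forms C3–C4 in place of C4–C5 by a B-alkyl Suzuki–Miyaura coupling under near-neutral conditions. Setting out from 12, oxidation (SO3·pyridine, DMSO, i-Pr2NEt, 0 °C) gives the epoxy aldehyde F2. Wittig methylenation (Ph3PCH3Br, KN(SiMe3)2, THF, −78 °C) gives the vinyl epoxide F3. Hydroboration of its terminal alkene with 9-borabicyclo[3.3.1]nonane gives the B-alkyl borane F4, which is used in the flask. It is coupled with the 2-bromoalkene (3-bromobut-3-en-1-yloxy)triisopropylsilane F5, made from purchased 3-bromobut-3-en-1-ol with i-Pr3SiCl and imidazole, using PdCl2(dppf), AsPh3 and Cs2CO3 in DMF/THF/H2O at rt. The coupling product is 17 itself, so the fallback comes back to the route at 17 and step 9 is no longer needed.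

3. Step 18. Zerovalent palladium and free triphenylphosphine may insert into or deoxygenate the O–O bond, the carboxylic acid may protodestannylate 30, or the Z,Z-diene may isomerise during a slow coupling. The fallback leaves out palladium and phosphine altogether and joins the same two compounds by a copper-mediated vinyl–vinyl coupling. Setting out from 28 and 30, stoichiometric Cu(O2CC4H3S) (copper thiophene-2-carboxylate, monovalent copper) in N-methylpyrrolidone at 0 °C transmetallates the stannane to a vinylcopper species that couples with the iodide with retention at both alkenes. The product is the target 31 itself, so the route is rejoined at 31 and no new compound is made on the way.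

Further compounds
F1 | step 11 | hydroxy mesylate: closed 3-methoxy-1,2-dioxane with free C7 hydroxyl and intact (10S)-mesylate (protonated form of 21) | O[C@@H](CC[C@@H](OS(C)(=O)=O)CCCCCCC#C[Si](C(C)C)(C(C)C)C(C)C)[C@H]1CCC(CCO[Si](C(C)C)(C(C)C)C(C)C)(OC)OO1
F2 | step 8 | epoxy aldehyde from 12 (epoxide and mesylate configurations unchanged) | O=C[C@@H]1O[C@H]1CC[C@@H](OS(C)(=O)=O)CCCCCCC#C[Si](C(C)C)(C(C)C)C(C)C
F3 | step 8 | vinyl epoxide from F2 (C4=C5 terminal alkene) | C=C[C@@H]1O[C@H]1CC[C@@H](OS(C)(=O)=O)CCCCCCC#C[Si](C(C)C)(C(C)C)C(C)C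
F4 | step 8 | B-alkyl-9-borabicyclo[3.3.1]nonane from F3 (boron on C4) | C(CB3C4CCCC3CCC4)[C@@H]1O[C@H]1CC[C@@H](OS(C)(=O)=O)CCCCCCC#C[Si](C(C)C)(C(C)C)C(C)C
F5 | step 8 | (3-bromobut-3-en-1-yloxy)triisopropylsilane | C=C(Br)CCO[Si](C(C)C)(C(C)C)C(C)C
F0 | step 18 | none | none
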